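I went looking for one constant behind these flasks, a rate: the percentages of the two earlier runs differ, but so do their charges.

| flask | solid substrate | remark | time |
|---|---|---|---|
| north-east | 0.068 M | run made earlier |  |
| east | 0.28 M | run made earlier |  |
| Wednesday's | 0.050 M |  | 30 min |
| Sunday's | 0.080 M |  | 30 min |
| Tuesday's | 0.12 M |  | 30 min |
| Saturday's | 0.15 M |  | 30 min |
| Friday's | 0.25 M |  | 30 min |

| run | time / min | target / % | isomer of the product A / % |
|---|---|---|---|
| north-east | 2.50 | 1.5 | 0 |
| north-east | 5.00 | 1.7 | 2.2 |
| north-east | 8.00 | 1.2 | 2.8 |
| north-east | 15.0 | 4.9 | 6.2 |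
| north-east | 30.0 | 8.6 | 13.9 |
| east | 2.50 | 0.5 | 0 |
| east | 8.00 | 1.3 | 1.2 |
| east | 15.0 | 1.4 | 1.5 |
| east | 20.0 | 0.4 | 2.6 |
| east | 30.0 | 4.1 | 2.3 |

(each reading ± 1 percentage point)

- given per volume of solution although it is solid: solid substrate
- at the start none of the solid substrate is in solution
- "hardly changes" means that all values lie within two and a half points (for a concentration: within two and a half percent of the largest)

- share of target in all that became target or isomer of the product A or isomer of the product B or over-reaction product for Wednesday's, Sunday's, Tuesday's, Saturday's, Friday's, in this order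
- how the row runs (rises all the way / falls, then rises / hardly changes / rises, then falls / falls all the way)

I turned each percentage into molarity through its own charge and took the gain of target plus isomer of the product A per minute over the whole run:

north-east: 5.10 × 10⁻⁴ M min⁻¹

east: 5.97 × 10⁻⁴ M min⁻¹

mean: 5.54 × 10⁻⁴ M min⁻¹

I called this mean the feed, the molarity of target plus isomer of the product A gained per minute while solid is present.

Over the first 15.0 min the rates were 5.03 × 10⁻⁴ M min⁻¹ north-east and 5.41 × 10⁻⁴ M min⁻¹ east. The charge rose by a factor of 4.12, but the rate rose by 1.08, far less than the charge, so I took the going into solution as the rate-limiting step. The readings showed no slowing with time: the second half ran at 1.03 of the first half's rate north-east and 1.21 east. With no slowing read, I expected 0.0166 M by the end in each asked flask as long as solid lasted, and so a flat row. I put its level below the 52.2 % of target in target plus isomer of the product A read from the pooled runs, by an amount these readings could not show.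

The forecast ran from 40 % on Wednesday's to 40 % on Friday's, hardly changes, holding that “Extra solid then changes nothing in solution”.

The flasks gave 16.8 % on Wednesday's and 17.2 % on Friday's, hardly changes.

    starting material ⇌ target (K = 0.340, k = 4.10 × 10⁻⁴ s⁻¹)
    starting material ⇌ isomer of the product A (K = 0.430, k = 8.00 × 10⁻⁴ s⁻¹)
    starting material ⇌ isomer of the product B (K = 1.40, k = 7.50 × 10⁻⁴ s⁻¹)
    solid substrate ⇌ starting material, rate k4*(cs4 - [starting material]) while solid is left; crystals form when [starting material] > cs4 (solubility = 0.190 M, k = 2.10 × 10⁻⁴ s⁻¹)
    2 starting material → self-condensation product (k = 0.00100 M⁻¹ s⁻¹)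
    target → over-reaction product (k = 2.70 × 10⁻⁴ s⁻¹)

In Friday's flask solid still stood at 74.0 % of the charge at 30.0 min, and dissolving ran alongside the passage of starting material to the target and both isomers; the feed gives 6.64 % of the charge as target plus isomer of the product A, and the flask held 6.33 %. In Wednesday's flask solid stood at 32.5 % at 15.0 min and 0 % at 30.0 min; the feed gives 33.2 % there, and the flask held 26.8 %.

(The runs stem from a simulated flask with constants of no real substance, noise included.)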